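The flask is read at 1.5 min, just past the half-life of J by step 1, 1.4 min, and the question is where the converted J has gone by then.

    J → X (k1 = 0.0084 s⁻¹)
    Z + X → ZX (k2 = 20 L mol⁻¹ s⁻¹)
    E + X → EX (k3 = 430 L mol⁻¹ s⁻¹)
    X → Q (k4 = 36 s⁻¹)
    G ⇌ E, rate k5*(cs5 - [E]) while solid is left; crystals form when [E] > cs5 (cs5 = 0.19 M, k5 = 0.0035 s⁻¹)
    E + ZX ⇌ EZX, settled at all times (K6 = 5.7 L mol⁻¹)

J 0.40 M; Z 1.20 M; G 0.240 M; time 1.5 min

- for ZX the EZX is counted in
- as a solid, counted per litre of solution: G
- at the start none of G is in solution
- run time (flask): 1.5 min

1. ZX and EZX together at 1.5 min, in percent of the J charged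
2. concentration of E in solution at 25 s, in percent of saturation
3. the change that raises the amount of ZX and EZX together at 1.5 min, in percent of the J charged most ("none" if none brings more than 2 percentage points) (epsilon / theta / zeta / none)
4. amount of ZX and EZX together at 1.5 min, in percent of the J charged, after epsilon

- epsilon: doubling the amount of Z, all else as stated
- theta: doubling the dissolution coefficient of step 5, all else as stated
- zeta: doubling the solubility in step 5, all else as stated

By hand, the exponent 0.756 means that 53.0 % of the J has been converted at the reading. X lasts about 0.0167 s, far shorter than the 119 s lifetime of J, so J to X is the rate-limiting step and each X is divided among its exits as it forms. With E left out and Z at its charge, the rate of X into ZX over the rate of X into ZX and Q gives 40.0 %, the Z share. That share of the converted J is 21.2 %, and E takes some of it. Doubling Z lifts the share to 57.1 %, which is 30.3 % of the J charged, a gain of 9.1 percentage points. Theta and zeta raise the supply of E, a rival of Z for X with the larger rate constant, 430 L mol⁻¹ s⁻¹ against 20 L mol⁻¹ s⁻¹, so this reckoning picks epsilon. Dissolution kept at its starting rate, with none of the E consumed, reckons to 8.75 % of saturation at 25 s.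

The forecast gave 18.7 % (range 17.5 % to 20 %), 6 % of saturation, epsilon, and 27.7 % after it, on the ground that “X is so short-lived that it simply splits J's slow decay among Z, E and the Q loss”.

The flask gives 18.9 %, with E at 5.89 % of saturation at 25 s, and epsilon brings 9.1 points to reach 28.0 %, while theta and zeta lose 1.4 points and 1.6 points. In this flask EX has taken 4.82 % of the J charged, and the Z share of the converted J less that amount is 19.3 %. In the neighbour flask with 0.72 M of Z, the share falls to 28.6 %, and with 5.59 % in EX it gives 13.6 %, where that flask holds 13.2 %.

Its constants are invented.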